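**Retrosynthetic overview**

1. Target ⇐ its 3,4-dihydro (chromanol) acid by a last-step dehydrogenation; the (2Z)-enoate ⇐ Still–Gennari olefination of a C7' aldehyde.
2. Key bond C5'–C6' and the (E)-C3'=C4' olefin ⇐ [3,3]-sigmatropic Johnson–Claisen rearrangement of an isopropenyl carbinol, itself made by a singlet-oxygen ene reaction on the prenyl terminus.
3. Pyran ring ⇐ O1–C8a closure of a hydroquinone tertiary carbinol by the carbinol oxygen, so C2 is kept with retention.
4. C4–C4a bond ⇐ hydroboration of the vinyl group of (S)-(+)-linalool and organoborane 1,4-addition to 2,3-dimethyl-1,4-benzoquinone; the only stereocentre (C2) is bought with linalool.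
5. Ring order: benzene ring bought as the quinone → dihydropyran ring closed in step 2 → oxidised to the 2H-pyran in step 10.

Assumption: (S)-(+)-linalool (coriandrol) is taken as a commercial, inexpensive starting material of high enantiomeric purity.

Locants: chromene atoms O1–C8a; side chain C1'–C12' counted from C2. The C2 centre is never touched after step 1; its CIP letter reads R only in 3, 7, 8 and 9, where boron or a C3' oxygen changes the priorities.

**Route**

Step 1
Reactants: 1 (S)-(+)-linalool [(3S)-3,7-dimethylocta-1,6-dien-3-ol]; 2 2,3-dimethyl-1,4-benzoquinone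
Product: 4 2-[(3S)-3-hydroxy-3,7-dimethyloct-6-en-1-yl]-5,6-dimethylbenzene-1,4-diol, via alkylcatecholborane 3 (not isolated)
Conditions: 1 (1.3 equiv), catecholborane (2.6 equiv), MeC(O)NMe2 (10 mol %), CH2Cl2, 40 °C; MeOH (quench); then 2 (1.0 equiv), DMPU, air (initiator), 0 °C → rt; aq. NaHCO3
Reagents that add atoms: none
Why: Anti-Markovnikov hydroboration with catecholborane touches only the monosubstituted vinyl group, and the B-alkylcatecholborane then transfers its primary alkyl radical in an oxygen-initiated chain 1,4-addition (Brown–Kabalka-type organoborane conjugate addition) to the unsubstituted C=C of the quinone, tautomerisation giving the hydroquinone, while the carbinol centre of 1 is not involved and no new stereocentre is formed.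

Step 2
Reactants: 4 2-[(3S)-3-hydroxy-3,7-dimethyloct-6-en-1-yl]-5,6-dimethylbenzene-1,4-diol
Product: 5 (2S)-2,7,8-trimethyl-2-(4-methylpent-3-en-1-yl)-3,4-dihydro-2H-chromen-6-ol
Conditions: p-TsOH·H2O (5 mol %), PhMe, 60 °C, Ar, dark
Reagents that add atoms: none
Why: Acid-catalysed cyclodehydration of a hydroquinone tertiary carbinol (the tocopherylhydroquinone-to-tocopherol ring closure), in which the tertiary hydroxyl adds to C8a of the ring-protonated keto tautomer and the former phenolic oxygen leaves as water, so the C2–O bond bought with 1 is never broken and C2 is obtained with retention, provided the acidity stays too low to ionise the carbinol or protonate the trisubstituted olefin.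

Step 3
Reactants: 5 (2S)-2,7,8-trimethyl-2-(4-methylpent-3-en-1-yl)-3,4-dihydro-2H-chromen-6-ol
Product: 6 tert-butyl(dimethyl){[(2S)-2,7,8-trimethyl-2-(4-methylpent-3-en-1-yl)-3,4-dihydro-2H-chromen-6-yl]oxy}silane
Conditions: TBSCl, imidazole, DMF, rt
Reagents that add atoms: tert-butyl(chloro)dimethylsilane (TBSCl), CC(C)(C)[Si](C)(C)Cl
Why: Standard silylation of the only hydroxyl masks the easily oxidised chromanol for the photooxygenation, hydride and strong-base steps that follow.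

Step 4
Reactants: 6 tert-butyl(dimethyl){[(2S)-2,7,8-trimethyl-2-(4-methylpent-3-en-1-yl)-3,4-dihydro-2H-chromen-6-yl]oxy}silane
Product: 8 (3RS)-5-[(2R)-6-{[tert-butyl(dimethyl)silyl]oxy}-2,7,8-trimethyl-3,4-dihydro-2H-chromen-2-yl]-2-methylpent-1-en-3-ol, via allylic hydroperoxide 7 (not isolated)
Conditions: O2, visible light, meso-tetraphenylporphyrin (cat.), CH2Cl2, 0 °C; then PPh3, 0 °C → rt
Reagents that add atoms: oxygen, O=O
Why: Schenck ene reaction of singlet oxygen with the trisubstituted olefin abstracts hydrogen on its disubstituted side (cis effect) and gives, after phosphine reduction, the isopropenyl carbinol 8 together with a separable tertiary allylic alcohol regioisomer (about 1:1), the new carbinol centre being formed unselectively and erased in step 5.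

Step 5
Reactants: 8 (3RS)-5-[(2R)-6-{[tert-butyl(dimethyl)silyl]oxy}-2,7,8-trimethyl-3,4-dihydro-2H-chromen-2-yl]-2-methylpent-1-en-3-ol
Product: 10 ethyl (4E)-7-[(2S)-6-{[tert-butyl(dimethyl)silyl]oxy}-2,7,8-trimethyl-3,4-dihydro-2H-chromen-2-yl]-4-methylhept-4-enoate, via ketene acetal 9 (not isolated)
Conditions: MeC(OEt)3 (solvent), EtCO2H (cat.), 140 °C, EtOH distilled off
Reagents that add atoms: triethyl orthoacetate, CC(OCC)(OCC)OCC
Why: Johnson–Claisen rearrangement, in which ketene acetal 9 undergoes a chair-like [3,3]-sigmatropic shift with the chain on the carbinol carbon equatorial (the axial alternative clashes 1,3-diaxially with OEt), forming the C5'–C6' bond and the (E)-trisubstituted C3'=C4' olefin with high selectivity while removing the carbinol stereocentre.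

Step 6
Reactants: 10 ethyl (4E)-7-[(2S)-6-{[tert-butyl(dimethyl)silyl]oxy}-2,7,8-trimethyl-3,4-dihydro-2H-chromen-2-yl]-4-methylhept-4-enoate
Product: 12 (4E)-7-[(2S)-6-{[tert-butyl(dimethyl)silyl]oxy}-2,7,8-trimethyl-3,4-dihydro-2H-chromen-2-yl]-4-methylhept-4-enal, via aluminium hemiacetal 11 (not isolated)
Conditions: (i-Bu)2AlH (1.1 equiv), CH2Cl2, −78 °C; MeOH, then aq. KNaC4H4O6
Reagents that add atoms: none
Why: Partial ester reduction with one equivalent of (i-Bu)2AlH at −78 °C stops at the tetrahedral aluminium hemiacetal 11, which releases the aldehyde only on work-up.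

Step 7
Reactants: 13 methyl 2-[bis(2,2,2-trifluoroethoxy)phosphoryl]acetate; 14 5-bromo-2-methylpent-2-ene
Product: 16 methyl 2-[bis(2,2,2-trifluoroethoxy)phosphoryl]-6-methylhept-5-enoate (racemic), via sodium phosphonoacetate 15 (not isolated)
Conditions: NaH, DMF, 0 °C; then 14, NaI (cat.), 60 °C
Reagents that add atoms: none
Why: SN2 C-alkylation of the stabilised phosphonoacetate anion by the primary homoallylic halide (iodide catalysis) installs the C9'–C12' arm, the new α-centre being racemic and lost in step 8.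

Step 8
Reactants: 12 (4E)-7-[(2S)-6-{[tert-butyl(dimethyl)silyl]oxy}-2,7,8-trimethyl-3,4-dihydro-2H-chromen-2-yl]-4-methylhept-4-enal; 16 methyl 2-[bis(2,2,2-trifluoroethoxy)phosphoryl]-6-methylhept-5-enoate
Product: 18 methyl (2Z,6E)-9-[(2S)-6-{[tert-butyl(dimethyl)silyl]oxy}-2,7,8-trimethyl-3,4-dihydro-2H-chromen-2-yl]-6-methyl-2-(4-methylpent-3-en-1-yl)nona-2,6-dienoate, via potassium phosphonate 17 (not isolated)
Conditions: 16, KN(SiMe3)2, 18-crown-6, THF, −78 °C; then 12, −78 °C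
Reagents that add atoms: none
Why: Still–Gennari variant of the Horner–Wadsworth–Emmons olefination, in which the electron-poor bis(trifluoroethyl)phosphonate with a crown-separated potassium ion eliminates faster than its adducts equilibrate and so gives the (Z)-trisubstituted enoate (ester cis to C6') under kinetic control.

Step 9
Reactants: 18 methyl (2Z,6E)-9-[(2S)-6-{[tert-butyl(dimethyl)silyl]oxy}-2,7,8-trimethyl-3,4-dihydro-2H-chromen-2-yl]-6-methyl-2-(4-methylpent-3-en-1-yl)nona-2,6-dienoate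
Product: 19 (2Z,6E)-9-[(2S)-6-hydroxy-2,7,8-trimethyl-3,4-dihydro-2H-chromen-2-yl]-6-methyl-2-(4-methylpent-3-en-1-yl)nona-2,6-dienoic acid
Conditions: LiOH·H2O (excess), THF/MeOH/H2O, 50 °C; then aq. HCl to pH 3
Reagents that add atoms: lithium hydroxide monohydrate (hydroxide oxygen ends up in CO2H), [Li+].[OH-].O
Why: Saponification of the methyl ester, in which aqueous hydroxide also cleaves the phenolic silyl ether, so both protecting groups fall in one operation without touching the olefin geometries.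

Step 10
Reactants: 19 (2Z,6E)-9-[(2S)-6-hydroxy-2,7,8-trimethyl-3,4-dihydro-2H-chromen-2-yl]-6-methyl-2-(4-methylpent-3-en-1-yl)nona-2,6-dienoic acid
Product: 20 (2Z,6E)-9-[(2S)-6-hydroxy-2,7,8-trimethyl-2H-chromen-2-yl]-6-methyl-2-(4-methylpent-3-en-1-yl)nona-2,6-dienoic acid
Conditions: DDQ (1.05 equiv), benzene, rt, Ar, dark
Reagents that add atoms: none
Why: DDQ dehydrogenation, in which hydride abstraction from benzylic C4 of the electron-rich 6-hydroxychroman (cation stabilised by O1) and loss of the C3 proton install the C3=C4 bond of the 2H-chromene, while the quaternary C2 is untouched and so keeps the (S) configuration bought with 1.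

**Compound list**

1 | (S)-(+)-linalool, (3S)-3,7-dimethylocta-1,6-dien-3-ol | CC(C)=CCC[C@](C)(O)C=C | starting material
2 | 2,3-dimethyl-1,4-benzoquinone | CC1=C(C)C(=O)C=CC1=O | starting material
3 | 2-{[(3R)-1-(1,3,2-benzodioxaborol-2-yl)-3,7-dimethyloct-6-en-3-yl]oxy}-1,3,2-benzodioxaborole | CC(C)=CCC[C@](C)(OB1Oc2ccccc2O1)CCB1Oc2ccccc2O1 | intermediate
4 | 2-[(3S)-3-hydroxy-3,7-dimethyloct-6-en-1-yl]-5,6-dimethylbenzene-1,4-diol | CC(C)=CCC[C@](C)(O)CCc1cc(O)c(C)c(C)c1O | intermediate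
5 | (2S)-2,7,8-trimethyl-2-(4-methylpent-3-en-1-yl)-3,4-dihydro-2H-chromen-6-ol | CC(C)=CCC[C@@]1(C)CCc2cc(O)c(C)c(C)c2O1 | intermediate
6 | tert-butyl(dimethyl){[(2S)-2,7,8-trimethyl-2-(4-methylpent-3-en-1-yl)-3,4-dihydro-2H-chromen-6-yl]oxy}silane | CC(C)=CCC[C@@]1(C)CCc2cc(O[Si](C)(C)C(C)(C)C)c(C)c(C)c2O1 | intermediate
7 | (3RS)-5-[(2R)-6-{[tert-butyl(dimethyl)silyl]oxy}-2,7,8-trimethyl-3,4-dihydro-2H-chromen-2-yl]-2-methylpent-1-en-3-yl hydroperoxide | C=C(C)C(OO)CC[C@@]1(C)CCc2cc(O[Si](C)(C)C(C)(C)C)c(C)c(C)c2O1 | intermediate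
8 | (3RS)-5-[(2R)-6-{[tert-butyl(dimethyl)silyl]oxy}-2,7,8-trimethyl-3,4-dihydro-2H-chromen-2-yl]-2-methylpent-1-en-3-ol | C=C(C)C(O)CC[C@@]1(C)CCc2cc(O[Si](C)(C)C(C)(C)C)c(C)c(C)c2O1 | intermediate
9 | tert-butyl({(2R)-2-[(3RS)-3-[(1-ethoxyethenyl)oxy]-4-methylpent-4-en-1-yl]-2,7,8-trimethyl-3,4-dihydro-2H-chromen-6-yl}oxy)dimethylsilane | C=C(C)C(OC(=C)OCC)CC[C@@]1(C)CCc2cc(O[Si](C)(C)C(C)(C)C)c(C)c(C)c2O1 | intermediate
10 | ethyl (4E)-7-[(2S)-6-{[tert-butyl(dimethyl)silyl]oxy}-2,7,8-trimethyl-3,4-dihydro-2H-chromen-2-yl]-4-methylhept-4-enoate | CCOC(=O)CC/C(C)=C/CC[C@@]1(C)CCc2cc(O[Si](C)(C)C(C)(C)C)c(C)c(C)c2O1 | intermediate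
11 | {[(4E)-7-[(2S)-6-{[tert-butyl(dimethyl)silyl]oxy}-2,7,8-trimethyl-3,4-dihydro-2H-chromen-2-yl]-1-ethoxy-4-methylhept-4-en-1-yl]oxy}bis(2-methylpropyl)alumane | CCOC(O[Al](CC(C)C)CC(C)C)CC/C(C)=C/CC[C@@]1(C)CCc2cc(O[Si](C)(C)C(C)(C)C)c(C)c(C)c2O1 | intermediate
12 | (4E)-7-[(2S)-6-{[tert-butyl(dimethyl)silyl]oxy}-2,7,8-trimethyl-3,4-dihydro-2H-chromen-2-yl]-4-methylhept-4-enal | O=CCC/C(C)=C/CC[C@@]1(C)CCc2cc(O[Si](C)(C)C(C)(C)C)c(C)c(C)c2O1 | intermediate
13 | methyl 2-[bis(2,2,2-trifluoroethoxy)phosphoryl]acetate | COC(=O)CP(=O)(OCC(F)(F)F)OCC(F)(F)F | starting material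
14 | 5-bromo-2-methylpent-2-ene | CC(C)=CCCBr | starting material
15 | sodium 2-[bis(2,2,2-trifluoroethoxy)phosphoryl]-1-methoxy-1-oxoethan-2-ide | [Na+].COC(=O)[CH-]P(=O)(OCC(F)(F)F)OCC(F)(F)F | intermediate
16 | methyl 2-[bis(2,2,2-trifluoroethoxy)phosphoryl]-6-methylhept-5-enoate (racemic) | COC(=O)C(CCC=C(C)C)P(=O)(OCC(F)(F)F)OCC(F)(F)F | intermediate
17 | potassium 2-[bis(2,2,2-trifluoroethoxy)phosphoryl]-1-methoxy-6-methyl-1-oxohept-5-en-2-ide | [K+].COC(=O)[C-](CCC=C(C)C)P(=O)(OCC(F)(F)F)OCC(F)(F)F | intermediate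
18 | methyl (2Z,6E)-9-[(2S)-6-{[tert-butyl(dimethyl)silyl]oxy}-2,7,8-trimethyl-3,4-dihydro-2H-chromen-2-yl]-6-methyl-2-(4-methylpent-3-en-1-yl)nona-2,6-dienoate | CC(C)=CCC/C(=C/CC/C(C)=C/CC[C@@]1(C)CCc2cc(O[Si](C)(C)C(C)(C)C)c(C)c(C)c2O1)C(=O)OC | intermediate
19 | (2Z,6E)-9-[(2S)-6-hydroxy-2,7,8-trimethyl-3,4-dihydro-2H-chromen-2-yl]-6-methyl-2-(4-methylpent-3-en-1-yl)nona-2,6-dienoic acid | CC(C)=CCC/C(=C/CC/C(C)=C/CC[C@@]1(C)CCc2cc(O)c(C)c(C)c2O1)C(=O)O | intermediate
20 | (2Z,6E)-9-[(2S)-6-hydroxy-2,7,8-trimethyl-2H-chromen-2-yl]-6-methyl-2-(4-methylpent-3-en-1-yl)nona-2,6-dienoic acid | CC(C)=CCC/C(=C/CC/C(C)=C/CC[C@@]1(C)C=Cc2cc(O)c(C)c(C)c2O1)C(=O)O | target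

**Step count and risks**

Total step count: 10. Longest linear sequence: 9 steps (steps 1–6, 8, 9, 10 from 1); step 7 is a one-step branch.

Steps most likely to fail:

Step 1 (the radical may attack the quinone oxygen, or the chain may be short). Fallback, setting out from 1 and rejoining at 4: the aryl–C4 bond is made by cross-coupling instead. Commercial 1,4-dimethoxy-2,3-dimethylbenzene is brominated (NBS, MeCN, rt) to 1-bromo-2,5-dimethoxy-3,4-dimethylbenzene F1. Compound 1 is hydroborated with 9-BBN-H (THF, rt) to (3R)-1-(9-borabicyclo[3.3.1]nonan-9-yl)-3,7-dimethyloct-6-en-3-ol F2, used without isolation. B-alkyl Suzuki–Miyaura coupling of F2 with F1 (PdCl2(dppf), aq. K3PO4, DMF, 60 °C) gives (3S)-1-(2,5-dimethoxy-3,4-dimethylphenyl)-3,7-dimethyloct-6-en-3-ol F3. Oxidative demethylation with (NH4)2Ce(NO3)6 (MeCN/H2O, 0 °C) gives 2-[(3S)-3-hydroxy-3,7-dimethyloct-6-en-1-yl]-5,6-dimethylcyclohexa-2,5-diene-1,4-dione F4, and aqueous Na2S2O4 reduces it to 4.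

Step 2 (the acid may ionise the carbinol and erode ee, or let the side-chain olefin cyclise onto the hydroxyl). Fallback, setting out from 4 and rejoining at 6: the ring is closed under basic conditions by C–O cross-coupling. Compound 4 is silylated at the less hindered hydroxyl (TBSCl 1.05 equiv, imidazole, DMF, 0 °C) to 4-{[tert-butyl(dimethyl)silyl]oxy}-6-[(3S)-3-hydroxy-3,7-dimethyloct-6-en-1-yl]-2,3-dimethylphenol F5. The remaining flanked phenol is converted with PhNTf2 and K2CO3 (MeCN, rt) to 4-{[tert-butyl(dimethyl)silyl]oxy}-6-[(3S)-3-hydroxy-3,7-dimethyloct-6-en-1-yl]-2,3-dimethylphenyl trifluoromethanesulfonate F6. Intramolecular etherification by the tertiary alcohol (Pd(OAc)2, 2-(di-tert-butylphosphino)-1,1'-binaphthyl, Cs2CO3, PhMe, 80 °C) then gives 6 directly, with retention because the carbinol C–O bond is not involved.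

Step 10 (over-oxidation of the free chromenol to quinone-methide or C5-coupled products). Fallback, setting out from 18 and rejoining at 20: the dehydrogenation is moved in front of the deprotection, so that DDQ acts by hydride abstraction on an aryl silyl ether with no free phenol or acid present. Ester 18 and DDQ (1,4-dioxane, 80 °C) give methyl (2Z,6E)-9-[(2S)-6-{[tert-butyl(dimethyl)silyl]oxy}-2,7,8-trimethyl-2H-chromen-2-yl]-6-methyl-2-(4-methylpent-3-en-1-yl)nona-2,6-dienoate F7. LiOH·H2O (THF/MeOH/H2O, 50 °C; aq. HCl) then removes the methyl ester and the silyl group to give 20.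

**Further compounds**

F1 | step 1 | 1-bromo-2,5-dimethoxy-3,4-dimethylbenzene | COc1cc(Br)c(OC)c(C)c1C
F2 | step 1 | (3R)-1-(9-borabicyclo[3.3.1]nonan-9-yl)-3,7-dimethyloct-6-en-3-ol | CC(C)=CCC[C@](C)(O)CCB1C2CCCC1CCC2
F3 | step 1 | (3S)-1-(2,5-dimethoxy-3,4-dimethylphenyl)-3,7-dimethyloct-6-en-3-ol | CC(C)=CCC[C@](C)(O)CCc1cc(OC)c(C)c(C)c1OC
F4 | step 1 | 2-[(3S)-3-hydroxy-3,7-dimethyloct-6-en-1-yl]-5,6-dimethylcyclohexa-2,5-diene-1,4-dione | CC(C)=CCC[C@](C)(O)CCC1=CC(=O)C(C)=C(C)C1=O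
F5 | step 2 | 4-{[tert-butyl(dimethyl)silyl]oxy}-6-[(3S)-3-hydroxy-3,7-dimethyloct-6-en-1-yl]-2,3-dimethylphenol | CC(C)=CCC[C@](C)(O)CCc1cc(O[Si](C)(C)C(C)(C)C)c(C)c(C)c1O
F6 | step 2 | 4-{[tert-butyl(dimethyl)silyl]oxy}-6-[(3S)-3-hydroxy-3,7-dimethyloct-6-en-1-yl]-2,3-dimethylphenyl trifluoromethanesulfonate | CC(C)=CCC[C@](C)(O)CCc1cc(O[Si](C)(C)C(C)(C)C)c(C)c(C)c1OS(=O)(=O)C(F)(F)F
F7 | step 10 | methyl (2Z,6E)-9-[(2S)-6-{[tert-butyl(dimethyl)silyl]oxy}-2,7,8-trimethyl-2H-chromen-2-yl]-6-methyl-2-(4-methylpent-3-en-1-yl)nona-2,6-dienoate | CC(C)=CCC/C(=C/CC/C(C)=C/CC[C@@]1(C)C=Cc2cc(O[Si](C)(C)C(C)(C)C)c(C)c(C)c2O1)C(=O)OC
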